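The earlier runs and the new flask are calculated with made-up constants; scatter was added.

The south run starts with more substrate than the north-east run, yet its last reading is 24.4% of the charge against 26.6%.

the same everywhere: initiator 15 mM

| charge | substrate | partner | temperature | remark | time |
|---|---|---|---|---|---|
| north-east | 0.12 M | 0.15 M | 55 °C | run made earlier |  |
| north-west | 0.13 M | 0.15 M | 66 °C | run made earlier |  |
| south | 0.17 M | 0.15 M | 55 °C | run made earlier |  |
| ash | 0.10 M | 0.150 M | 60 °C |  | 20 h |
| elm | 0.15 M | 0.150 M | 60 °C |  | 12 h |

| run | time / h | target / % |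
|---|---|---|
| north-east | 2.00 | 6.8 |
| north-east | 4.00 | 14.7 |
| north-east | 6.00 | 17.5 |
| north-east | 8.00 | 20.3 |
| north-east | 10.0 | 26.6 |
| north-west | 0.833 | 9.6 |
| north-west | 2.50 | 20.6 |
| north-west | 5.00 | 34.8 |
| north-west | 8.00 | 43.8 |
| north-west | 10.0 | 47.9 |
| south | 2.00 | 6.2 |
| south | 4.00 | 10.9 |
| south | 6.00 | 17.9 |
| south | 8.00 | 20.7 |
| south | 10.0 | 24.4 |

(standard deviation of a reading: 1 percentage point)

- percent here means substrate units held: one side product counts as two
- what is said of by-product includes idle adduct
- candidate steps: initiator -> 2 initiating radical; substrate + initiating radical -> capped initiator + first chain carrier; partner + first chain carrier -> target + second chain carrier; substrate + second chain carrier -> by-product + first chain carrier; 2 second chain carrier -> ended chains; substrate <-> dormant form; substrate + by-product <-> idle adduct; substrate + target -> side product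

* the winner by amount of target, in percent of the substrate charged; "neither" if no more than 2 percentage points parts them (ash / elm / neither)
* how much target is there at the end, in percent of the substrate charged: ash
* how much target is there at the end, in percent of the substrate charged: elm

1. Charge. From those last readings, the yield fraction goes as the substrate charge to the power −0.248. The gap is 2.2 percentage points with a scatter of 1 point per reading, so this exponent is rough.

2. Balance. In ash, substrate is the limiting reagent, so you work in fractions of its charge. Let u be the fraction not yet target, and treat its fall as a first-order decay: the time constant is elapsed time over −ln u. The last readings give 32.3 h at 55 °C and 15.3 h at 66 °C.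

3. Temperature. Taking the logarithm of the constant as straight in temperature, 60 °C gives 23.0 h. This is the yield time constant, the quantity you carry.

4. First number. Held constant, it gives 58.0% for ash and 40.7% for elm.

5. Weak link. The constant does not hold still: the north-west run gives 11.7 h at 5.00 h but 15.3 h at 10.0 h, which is growth as elapsed time to the power 0.392. Stretched this way from 10.0 h, it becomes 30.2 h for ash and 24.7 h for elm. Rounding the step 1 power to a quarter and scaling each yield from the north-west charge with it, you commit to 51.7% for ash and 37.1% for elm.

The forecast names ash, with ash at 54% (46% to 62%) and elm at 39% (33% to 45%), both above your figures, and holds that “percent yield falls only weakly with substrate”.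

The flasks give 51.5% for ash and 36.6% for elm, so ash wins.

    initiator → 2 initiating radical (k = 1.30 × 10⁻⁵ s⁻¹, Ea = 110 kJ mol⁻¹)
    substrate + initiating radical → capped initiator + first chain carrier (k = 24000 M⁻¹ s⁻¹, Ea = 25.0 kJ mol⁻¹)
    partner + first chain carrier → target + second chain carrier (k = 160 M⁻¹ s⁻¹, Ea = 54.0 kJ mol⁻¹)
    substrate + second chain carrier → by-product + first chain carrier (k = 400 M⁻¹ s⁻¹, Ea = 46.0 kJ mol⁻¹)
    2 second chain carrier → ended chains (k = 1.20 × 10⁸ M⁻¹ s⁻¹, Ea = 14.0 kJ mol⁻¹)
    substrate ⇌ dormant form (K = 1.20, k = 1.80 × 10⁻⁵ s⁻¹, Ea = 107 kJ mol⁻¹, ΔH = −80.0 kJ mol⁻¹)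
    substrate + by-product ⇌ idle adduct, settled at all times (K = 8.80 M⁻¹, ΔH = −78.0 kJ mol⁻¹)
    substrate + target → side product (k = 4.60 × 10⁻⁵ M⁻¹ s⁻¹, Ea = 77.0 kJ mol⁻¹)
    (constants at 60 °C)

Your yield time constant of 23.0 h, stretched to 24.7 h, gave elm 37.1% where the flask gives 36.6%. Now take a neighbour of elm, charged with 0.090 M of substrate and run for the same 12 h. Keeping the stretched constant, you get 38.5% before the charge is counted. The charge factor of 1.10 raises this to 42.1%. That neighbour ends with substrate at 23.0% of its charge and target at 43.0%.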